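## The problem

The target 16 is an isoflavan quinone. A 6,7,8-trimethoxychroman (benzene ring A fused to pyran ring C) carries at C3 a fully substituted 2,3,5-trimethoxy-1,4-benzoquinone (ring B, numbered here with C1 and C4 as carbonyl carbons, C2, C3 and C5 methoxylated, C6 bound to C3 of the chroman). Ring B is hexasubstituted. As an aromatic precursor it would be a pentaoxygenated benzene that no simple building block supplies, and it would have to be oxidised next to ring A, itself a tetraoxygenated arene whose O1/C6-OMe para pair is also a quinone precursor. The only stereocentre, C3 (S), lies between two methylene groups (C2, C4) and ring B, so nothing in the molecule can relay its configuration and a reagent-controlled step must set it. In the quinone the C3–H is vinylogously acidic (quinone methide tautomer) and the methoxyquinone is a set of vinylogous esters, so ring B should be unveiled last and under neutral conditions. The feature that opens the problem is the C1(=O)–C2(OMe)=C3(OMe)–C4(=O) segment of ring B: four contiguous carbons with exactly the oxygen pattern of dimethyl squarate 10, while the remaining ring atoms C5(OMe)=C6(chromanyl) are a methyl enol ether. Ring B can therefore be grown from a four-membered ring and a two-carbon enol ether by a strain-driven ring expansion, with C3 already in place.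

## Retrosynthesis

Ring B (16 to 15 to 12). Quinone 16 is taken back to hydroquinone 15 (a redox change only) and 15 to the 4-alkenyl-4-hydroxycyclobutenone 12. The cut runs through the C4–C5 bond of ring B and restores the σ bond between the two former squarate carbonyl carbons (C1–C4). Against the neighbouring cuts (the ring B–C3 bond or the C–O bonds of a preformed benzene) it avoids a pentaoxygenated arene and an oxidative demethylation beside ring A. 12 is an isomer of 15 but is assembled from two simple parts, so one thermal step creates the whole hexasubstituted ring. The forward reaction must open the cyclobutenone with the hydroxyl turning outward, close dienylketene 13 through dienone 14 faster than the ketene is trapped, and leave C3 untouched at about 140 °C.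

The C1–C6 bond of ring B (12 to 9 and 10). 12 is cut between the carbinol carbon and the alkenyl carbon into dimethyl squarate 10 and vinyllithium 11, which comes from vinyl bromide 9. Of the two ways to place the enol ether on C5/C6, the anion on the carbon bearing the chromanyl group is chosen because halogen–lithium exchange outruns any deprotonation of ring A. The regioisomeric α-methoxyvinyl anion would need a strong base in the presence of the C5–H of ring A. Precursor 9 holds only rings A and C and three further atoms. The forward step must exchange and add at −78 °C before 11 undergoes β-elimination, and must stop at mono-addition to 10.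

The vinyl bromide (9 to 7 to 6). The C–Br bond of 9 is traced to enol ether 7 through dibromo ether 8 (halogenation, then dehydrohalogenation), and the C=C bond of 7 to aldehyde 6 by a Wittig cut. This keeps every bond change away from C3, in contrast to a cut at the C3–alkenyl bond, which would need a configurationally unstable C3 nucleophile. The formyl carbon of 6 ends as C6 of ring B and the Wittig carbon as C5, so 6 is simpler by the whole of ring B. The forward steps require that the α-branched, β-aryloxy aldehyde 6 reacts before it enolises and that the halogen finds the enol ether, not ring A.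

The stereocentre (6 to 5 to 4). 6 is the oxidation product of alcohol 5, and 5 arises by hydrogenation of the C3=C4 bond of allylic alcohol 4. Setting C3 here, on a small chromene without ring B, is preferred over a late hydrogenation of a 3-aryl chromene: the alkene is unhindered, the hydroxymethyl group is the handle needed later, and 2-substituted 3-aryl allylic alcohols are a proven substrate class for cationic iridium P,N catalysts. 4 is achiral and two steps from purchased material. The forward step must discriminate the faces of a trisubstituted alkene, and all later steps must avoid epimerising C3.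

The pyran ring (4 to 3 to 1 and 2). 4 is the 1,2-reduction product of enal 3, and 3 is cut at O1–C2 and C3–C4 into salicylaldehyde 1 and acrolein 2. This double cut is preferred over closing O1–C2 alone on an acyclic chain, which would need protecting-group and redox steps. Both precursors are single-ring or acyclic compounds. The forward reaction (oxa-Michael addition, aldol condensation) must build ring C and the formyl handle in one operation.

## Roads not taken

Alternative 1: the most obvious plan keeps ring B as a pentamethoxyphenyl group and cuts only the C3–H/C4–H bonds. Forward key step: iridium-catalysed asymmetric hydrogenation of isoflavene A1 to isoflavan A2, then oxidative demethylation with (NH4)2Ce(NO3)6 to 16. The chosen plan is better for three reasons. A1 needs a pentaoxygenated aryl donor that itself takes several steps. The twisted, doubly ortho-substituted aryl group shields the C3=C4 bond. The final oxidation must tell ring B from ring A, whose O1/C6-OMe para pair can also go to a quinone with opening of ring C.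

Alternative 2: cut O1–C2 and C3–C4 of the chroman. Forward key step: auxiliary-controlled benzylation of an acyl oxazolidinone of arylacetic acid A3 with an O-protected ring A benzylic bromide, reductive removal of the auxiliary to phenol-alcohol A4, Mitsunobu closure to A2 and oxidation. The chosen plan is better because this route needs the same scarce pentaoxygenated acid A3 and the same unselective end-game oxidation. It also uses a stoichiometric auxiliary and several protecting-group and redox steps between alkylation and ring closure.

Alternative 3: cut the ring B–C3 bond directly. Forward key step: decarboxylative radical alkylation (AgNO3, (NH4)2S2O8) of trimethoxyquinone A5 with chroman acid A6, which would give A7. This is the shortest route on paper, but the C3 radical is planar and flanked by two nearly equivalent methylene groups, so there is no handle for enantiocontrol and A7 is racemic. A5 also has to be made. The chosen plan uses the same chroman C3 unit but keeps C3 tetrahedral from step 3 to the end.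

Key step: step 8

Assumption: salicylaldehyde 1 is treated as a catalogue compound, and the C3 descriptor of the target SMILES is read as S.

## Steps

Step 1
Reactants: 1 2-hydroxy-3,4,5-trimethoxybenzaldehyde; 2 acrolein (prop-2-enal)
Product: 3 6,7,8-trimethoxy-2H-chromene-3-carbaldehyde
Conditions: K2CO3, 1,4-dioxane, reflux
Reagents that add atoms: none
Why: Oxa-Michael addition of the phenoxide to acrolein, intramolecular aldol closure onto the aryl aldehyde and dehydration (the standard salicylaldehyde–acrolein chromene annulation) should build ring C and the C3 formyl handle in one operation.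

Step 2
Reactants: 3 6,7,8-trimethoxy-2H-chromene-3-carbaldehyde
Product: 4 (6,7,8-trimethoxy-2H-chromen-3-yl)methanol
Conditions: NaBH4, CeCl3·7H2O, MeOH, 0 °C
Reagents that add atoms: none
Why: Luche reduction should give clean 1,2-reduction of the enal and leave the C3=C4 bond for the asymmetric step.

Step 3
Reactants: 4 (6,7,8-trimethoxy-2H-chromen-3-yl)methanol
Product: 5 [(3S)-6,7,8-trimethoxy-3,4-dihydro-2H-chromen-3-yl]methanol
Conditions: H2 (50 bar), [Ir(cod)(tBu-PHOX)][B(C6H3(CF3)2)4] (1 mol %; tBu-PHOX = 4-tert-butyl-2-[2-(diphenylphosphanyl)phenyl]-4,5-dihydrooxazole, antipode chosen to give (S)-5), CH2Cl2, 23 °C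
Reagents that add atoms: none
Why: Asymmetric hydrogenation of a trisubstituted, aryl-conjugated allylic alcohol with a cationic iridium P,N catalyst; 4 is a ring-constrained member of the 2-substituted 3-aryl allylic alcohol class for which these catalysts are established. The chiral ligand pocket selects the face of C3=C4 to which hydrogen is delivered and so sets C3, the only stereocentre of the route.

Step 4
Reactants: 5 [(3S)-6,7,8-trimethoxy-3,4-dihydro-2H-chromen-3-yl]methanol
Product: 6 (3R)-6,7,8-trimethoxy-3,4-dihydro-2H-chromene-3-carbaldehyde
Conditions: Dess–Martin periodinane, CH2Cl2, 0 to 23 °C; crude aldehyde used at once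
Reagents that add atoms: none
Why: Neutral hypervalent-iodine oxidation should not enolise the α-branched aldehyde; the descriptor changes from S to R only because the formyl group outranks C2, the spatial arrangement is unchanged.

Step 5
Reactants: 6 (3R)-6,7,8-trimethoxy-3,4-dihydro-2H-chromene-3-carbaldehyde
Product: 7 (3S)-6,7,8-trimethoxy-3-(2-methoxyethenyl)-3,4-dihydro-2H-chromene (E/Z mixture)
Conditions: MeOCH2PPh3Cl, KN(SiMe3)2, THF, 0 °C; then 6, −78 to 0 °C
Reagents that add atoms: (methoxymethyl)triphenylphosphonium chloride, COC[P+](c1ccccc1)(c1ccccc1)c1ccccc1.[Cl-]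
Why: Wittig methoxymethylenation; the non-stabilised ylide should add to the aldehyde at −78 °C faster than it deprotonates C3, and the alkene geometry is irrelevant because both isomers converge later.

Step 6
Reactants: 7 (3S)-6,7,8-trimethoxy-3-(2-methoxyethenyl)-3,4-dihydro-2H-chromene
Product: 9 (3R)-3-(1-bromo-2-methoxyethenyl)-6,7,8-trimethoxy-3,4-dihydro-2H-chromene (E/Z mixture), via dibromo ether 8 (not isolated)
Conditions: Br2 (1.0 equiv), CH2Cl2, −78 °C; then iPr2NEt, −78 to 23 °C
Reagents that add atoms: bromine, BrBr
Why: Standard bromination–dehydrobromination of an enol ether: bromine adds to the electron-rich alkene far faster than to ring A at −78 °C. In 8 the bromide on the acetal carbon is the labile one, so the amine removes the proton from the neighbouring CHBr carbon and the 2-bromo enol ether results; C3 is not involved.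

Step 7
Reactants: 9 (3R)-3-(1-bromo-2-methoxyethenyl)-6,7,8-trimethoxy-3,4-dihydro-2H-chromene; 10 dimethyl squarate (3,4-dimethoxycyclobut-3-ene-1,2-dione)
Product: 12 4-hydroxy-2,3-dimethoxy-4-{2-methoxy-1-[(3S)-6,7,8-trimethoxy-3,4-dihydro-2H-chromen-3-yl]ethenyl}cyclobut-2-en-1-one (mixture of alkene and carbinol isomers), via vinyllithium 11 (not isolated)
Conditions: t-BuLi (2.1 equiv), THF, −78 °C; then 10, THF, −78 °C; aq. NH4Cl at −78 °C
Reagents that add atoms: none
Why: Bromine–lithium exchange on a vinyl bromide is faster at −78 °C than any deprotonation of ring A or of C3. Alkenyllithium reagents add once to one carbonyl of squarate esters, because the alkoxide formed deactivates the second carbonyl; this 1,2-addition makes the C1–C6 bond of the future ring B.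

Step 8
Reactants: 12 4-hydroxy-2,3-dimethoxy-4-{2-methoxy-1-[(3S)-6,7,8-trimethoxy-3,4-dihydro-2H-chromen-3-yl]ethenyl}cyclobut-2-en-1-one
Product: 16 2,3,5-trimethoxy-6-[(3S)-6,7,8-trimethoxy-3,4-dihydro-2H-chromen-3-yl]cyclohexa-2,5-diene-1,4-dione, via dienylketene 13 (not isolated), via cyclohexadienone 14 (not isolated), via hydroquinone 15 (not isolated)
Conditions: p-xylene, 138 °C, argon; then Ag2O, 23 °C
Reagents that add atoms: none
Why: On heating, the cyclobutenone of 12 undergoes thermal conrotatory 4π electrocyclic ring opening, and torquoselectivity turns the donor hydroxyl outward and the alkenyl group inward, so dienylketene 13 is formed in the geometry needed for closure. Ring B is then closed by a thermal disrotatory 6π electrocyclisation in which the ketene carbon (future C4) bonds to the enol-ether terminus (future C5); dienone 14 enolises to hydroquinone 15, and release of four-ring strain plus aromatisation drive the cascade. The closest known reaction type is the Moore–Liebeskind ring expansion of 4-alkenyl-4-hydroxycyclobutenones made from squarate esters, which is established for alkoxy-substituted alkenyl groups. No stereocentre is created: C3 is never part of a π system or an enolisable position during the cascade, and the alkene and carbinol isomers of 12 converge on one achiral ring. Regioselectivity cannot fail, because the squarate-derived C1–C4 unit carries the same substituent on C2 and C3, so only one hexasubstituted ring can form. The selectivity the step needs is oxidation of ring B in the presence of the tetraoxygenated ring A; this is secured by delivering ring B at the hydroquinone level, which Ag2O oxidises at room temperature while the fully etherified ring A is inert. Neutral conditions throughout avoid the quinone methide tautomer, so the configuration set in step 3 should survive.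

## Compound list

1 | 2-hydroxy-3,4,5-trimethoxybenzaldehyde | O=Cc1cc(OC)c(OC)c(OC)c1O | starting material
2 | acrolein (prop-2-enal) | C=CC=O | starting material
3 | 6,7,8-trimethoxy-2H-chromene-3-carbaldehyde | O=CC1=Cc2cc(OC)c(OC)c(OC)c2OC1 | intermediate
4 | (6,7,8-trimethoxy-2H-chromen-3-yl)methanol | OCC1=Cc2cc(OC)c(OC)c(OC)c2OC1 | intermediate
5 | [(3S)-6,7,8-trimethoxy-3,4-dihydro-2H-chromen-3-yl]methanol | OC[C@H]1COc2c(cc(OC)c(OC)c2OC)C1 | intermediate
6 | (3R)-6,7,8-trimethoxy-3,4-dihydro-2H-chromene-3-carbaldehyde | O=C[C@H]1COc2c(cc(OC)c(OC)c2OC)C1 | intermediate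
7 | (3S)-6,7,8-trimethoxy-3-(2-methoxyethenyl)-3,4-dihydro-2H-chromene (E/Z mixture) | COC=C[C@H]1COc2c(cc(OC)c(OC)c2OC)C1 | intermediate
8 | (3R)-3-(1,2-dibromo-2-methoxyethyl)-6,7,8-trimethoxy-3,4-dihydro-2H-chromene (diastereomer mixture, not isolated) | COC(Br)C(Br)[C@H]1COc2c(cc(OC)c(OC)c2OC)C1 | intermediate
9 | (3R)-3-(1-bromo-2-methoxyethenyl)-6,7,8-trimethoxy-3,4-dihydro-2H-chromene (E/Z mixture) | COC=C(Br)[C@H]1COc2c(cc(OC)c(OC)c2OC)C1 | intermediate
10 | dimethyl squarate (3,4-dimethoxycyclobut-3-ene-1,2-dione) | COC1=C(OC)C(=O)C1=O | starting material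
11 | {2-methoxy-1-[(3S)-6,7,8-trimethoxy-3,4-dihydro-2H-chromen-3-yl]ethenyl}lithium (not isolated) | COC=C([Li])[C@H]1COc2c(cc(OC)c(OC)c2OC)C1 | intermediate
12 | 4-hydroxy-2,3-dimethoxy-4-{2-methoxy-1-[(3S)-6,7,8-trimethoxy-3,4-dihydro-2H-chromen-3-yl]ethenyl}cyclobut-2-en-1-one (alkene and carbinol isomers) | COC=C([C@H]1COc2c(cc(OC)c(OC)c2OC)C1)C3(O)C(OC)=C(OC)C3=O | intermediate
13 | 4-hydroxy-2,3,6-trimethoxy-5-[(3S)-6,7,8-trimethoxy-3,4-dihydro-2H-chromen-3-yl]hexa-1,3,5-trien-1-one (dienylketene, not isolated) | O=C=C(OC)C(OC)=C(O)C(=COC)[C@H]1COc2c(cc(OC)c(OC)c2OC)C1 | intermediate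
14 | 4-hydroxy-2,3,6-trimethoxy-5-[(3S)-6,7,8-trimethoxy-3,4-dihydro-2H-chromen-3-yl]cyclohexa-2,4-dien-1-one (not isolated) | COC1C(=O)C(OC)=C(OC)C(O)=C1[C@H]2COc3c(cc(OC)c(OC)c3OC)C2 | intermediate
15 | 2,3,5-trimethoxy-6-[(3S)-6,7,8-trimethoxy-3,4-dihydro-2H-chromen-3-yl]benzene-1,4-diol (not isolated) | COc1c(OC)c(O)c([C@H]2COc3c(cc(OC)c(OC)c3OC)C2)c(OC)c1O | intermediate
16 | 2,3,5-trimethoxy-6-[(3S)-6,7,8-trimethoxy-3,4-dihydro-2H-chromen-3-yl]cyclohexa-2,5-diene-1,4-dione | COC1=C(OC)C(=O)C([C@H]2COc3c(cc(OC)c(OC)c3OC)C2)=C(OC)C1=O | target

## Step count and risks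

Total step count: 8. Longest linear sequence: 8 steps (1 to 16); 10 enters at step 7 as a purchased partner.

Step 8 (key step). The most likely failure is inward rotation of the hydroxyl for part of the material during ring opening, so that the ketene is captured by oxygen and a butenolide forms instead of ring B. A second risk is slow electrocyclisation of the alkene isomer whose methoxy group points into the triene, giving the ketene time to decay. The fallback sets out from 12 and returns at 15. The carbinol is capped with Me3SiOTf/Et3N to give 2,3-dimethoxy-4-{2-methoxy-1-[(3S)-6,7,8-trimethoxy-3,4-dihydro-2H-chromen-3-yl]ethenyl}-4-[(trimethylsilyl)oxy]cyclobut-2-en-1-one F1. With no O–H left the lactone channel is closed, and the bulkier donor reinforces outward rotation. Thermolysis in p-xylene should then give 2,3,6-trimethoxy-5-[(3S)-6,7,8-trimethoxy-3,4-dihydro-2H-chromen-3-yl]-4-[(trimethylsilyl)oxy]phenol F2. Bu4NF releases 15, which is oxidised with Ag2O as in step 8.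

Step 7. The most likely failure is β-elimination within vinyllithium 11 (loss of methoxide from the isomer with lithium and methoxy anti) before it meets 10, which lowers the yield and produces an acetylide that adds instead. Double addition to 10 is a lesser risk. The fallback sets out from 9 and returns at 15. Dehydrobromination of 9 with LiN(iPr)2 should give (3S)-6,7,8-trimethoxy-3-(methoxyethynyl)-3,4-dihydro-2H-chromene F3. Syn-hydrostannation with Bu3SnH and catalytic Pd(PPh3)4 places tin on the oxygen-bearing carbon and gives tributyl{1-methoxy-2-[(3S)-6,7,8-trimethoxy-3,4-dihydro-2H-chromen-3-yl]ethenyl}stannane F4. Tin–lithium exchange with n-BuLi at −78 °C gives {1-methoxy-2-[(3S)-6,7,8-trimethoxy-3,4-dihydro-2H-chromen-3-yl]ethenyl}lithium F5, which has no β-leaving group. Addition to 10 gives 4-hydroxy-2,3-dimethoxy-4-{1-methoxy-2-[(3S)-6,7,8-trimethoxy-3,4-dihydro-2H-chromen-3-yl]ethenyl}cyclobut-2-en-1-one F6. Because the squarate-derived half of ring B is symmetric, thermolysis of F6 under the conditions of step 8 converges on 15.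

Step 6. The most likely failure is electrophilic attack on ring A, either bromination at C5 or Friedel–Crafts-type capture of the transient α-bromo oxocarbenium ion by C5, in competition with the elimination. The fallback sets out from 7 and returns at 9. N-Bromosuccinimide in methanol at 0 °C, where the solvent traps the oxocarbenium ion as it forms, should give (3R)-3-(1-bromo-2,2-dimethoxyethyl)-6,7,8-trimethoxy-3,4-dihydro-2H-chromene F7. Elimination of methanol with Me3SiOTf/iPr2NEt, with the amine present from the start, then gives 9.

Step 3. The most likely failure is insufficient facial discrimination, or isomerisation of the allylic alcohol to the saturated aldehyde by the iridium hydride, which bypasses the enantio-determining hydrogen transfer. The fallback sets out from 3 and returns at 5. Oxidation of 3 with NaClO2/NaH2PO4/2-methylbut-2-ene gives 6,7,8-trimethoxy-2H-chromene-3-carboxylic acid F8. Carboxylate-directed hydrogenation with Ru(OAc)2(BINAP) (antipode chosen for the R acid) should give (3R)-6,7,8-trimethoxy-3,4-dihydro-2H-chromene-3-carboxylic acid F9, which can be enriched by crystallisation of an amine salt. BH3·SMe2 reduces F9 to 5.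

## Further compounds

F1 | step 8 | 2,3-dimethoxy-4-{2-methoxy-1-[(3S)-6,7,8-trimethoxy-3,4-dihydro-2H-chromen-3-yl]ethenyl}-4-[(trimethylsilyl)oxy]cyclobut-2-en-1-one | COC=C([C@H]1COc2c(cc(OC)c(OC)c2OC)C1)C3(O[Si](C)(C)C)C(OC)=C(OC)C3=O
F2 | step 8 | 2,3,6-trimethoxy-5-[(3S)-6,7,8-trimethoxy-3,4-dihydro-2H-chromen-3-yl]-4-[(trimethylsilyl)oxy]phenol | COc1c(OC)c(O[Si](C)(C)C)c([C@H]2COc3c(cc(OC)c(OC)c3OC)C2)c(OC)c1O
F3 | step 7 | (3S)-6,7,8-trimethoxy-3-(methoxyethynyl)-3,4-dihydro-2H-chromene | COC#C[C@H]1COc2c(cc(OC)c(OC)c2OC)C1
F4 | step 7 | tributyl{1-methoxy-2-[(3S)-6,7,8-trimethoxy-3,4-dihydro-2H-chromen-3-yl]ethenyl}stannane | CCCC[Sn](CCCC)(CCCC)C(OC)=C[C@H]1COc2c(cc(OC)c(OC)c2OC)C1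
F5 | step 7 | {1-methoxy-2-[(3S)-6,7,8-trimethoxy-3,4-dihydro-2H-chromen-3-yl]ethenyl}lithium | COC([Li])=C[C@H]1COc2c(cc(OC)c(OC)c2OC)C1
F6 | step 7 | 4-hydroxy-2,3-dimethoxy-4-{1-methoxy-2-[(3S)-6,7,8-trimethoxy-3,4-dihydro-2H-chromen-3-yl]ethenyl}cyclobut-2-en-1-one | COC(=C[C@H]1COc2c(cc(OC)c(OC)c2OC)C1)C3(O)C(OC)=C(OC)C3=O
F7 | step 6 | (3R)-3-(1-bromo-2,2-dimethoxyethyl)-6,7,8-trimethoxy-3,4-dihydro-2H-chromene | COC(OC)C(Br)[C@H]1COc2c(cc(OC)c(OC)c2OC)C1
F8 | step 3 | 6,7,8-trimethoxy-2H-chromene-3-carboxylic acid | OC(=O)C1=Cc2cc(OC)c(OC)c(OC)c2OC1
F9 | step 3 | (3R)-6,7,8-trimethoxy-3,4-dihydro-2H-chromene-3-carboxylic acid | OC(=O)[C@H]1COc2c(cc(OC)c(OC)c2OC)C1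
A1 | alternative 1 | 6,7,8-trimethoxy-3-(2,3,4,5,6-pentamethoxyphenyl)-2H-chromene | COc1cc2C=C(COc2c(OC)c1OC)c1c(OC)c(OC)c(OC)c(OC)c1OC
A2 | alternative 1 | (3S)-6,7,8-trimethoxy-3-(2,3,4,5,6-pentamethoxyphenyl)-3,4-dihydro-2H-chromene | COc1c(OC)c(OC)c(OC)c(OC)c1[C@H]2COc3c(cc(OC)c(OC)c3OC)C2
A3 | alternative 2 | 2-(2,3,4,5,6-pentamethoxyphenyl)acetic acid | COc1c(OC)c(OC)c(OC)c(OC)c1CC(O)=O
A4 | alternative 2 | (2S)-3-(2-hydroxy-3,4,5-trimethoxyphenyl)-2-(2,3,4,5,6-pentamethoxyphenyl)propan-1-ol | COc1c(OC)c(OC)c(OC)c(OC)c1[C@H](Cc2cc(OC)c(OC)c(OC)c2O)CO
A5 | alternative 3 | 2,3,5-trimethoxycyclohexa-2,5-diene-1,4-dione | COC1=CC(=O)C(OC)=C(OC)C1=O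
A6 | alternative 3 | rac-6,7,8-trimethoxy-3,4-dihydro-2H-chromene-3-carboxylic acid | OC(=O)C1COc2c(cc(OC)c(OC)c2OC)C1
A7 | alternative 3 | rac-2,3,5-trimethoxy-6-(6,7,8-trimethoxy-3,4-dihydro-2H-chromen-3-yl)cyclohexa-2,5-diene-1,4-dione | COC1=C(OC)C(=O)C(C2COc3c(cc(OC)c(OC)c3OC)C2)=C(OC)C1=O
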